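Ring A of the 5,7-dihydroxyflavone half (flavone 1) is an acylphloroglucinol: oxygen at C5, C7 and C8a, acyl carbon C4 on C4a. The route therefore disconnects C4a–C5 and carries C5, C6, C7 and C8 as a methyl acetoacetate chain on a 2-aryl-4-pyranone that already holds O1, C2, C3, C4, C4a and C8a. One Mg(OMe)2-mediated Claisen closure forms C4a–C5 and aromatises ring A with both hydroxyls free. The precursor is a biaryl: ring B bears this pyranonyl keto ester and, ortho to its methoxy group, C8 of the finished 5,6,7,4'-tetramethoxyflavone (flavone 2), joined earlier by Suzuki coupling at the methylpyranone stage.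

Key step: step 11

Remark on stereochemistry: the axis between C3' of flavone 1 and C8 of flavone 2 carries only three small oxygen-based ortho substituents and is taken to rotate freely, in line with the target SMILES, which holds no stereodescriptor; no stereocentre has to be set.

Remark on design: boron is placed on ring B and not on C8 of flavone 2, because a 2,6-dioxygenated arylboronate would be prone to protodeboronation. The biaryl bond is made before the chain is extended, so the base-labile keto ester never meets hot aqueous base. The ester is a methyl ester matched to the methoxide base.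

Step 1
Reactants: 1 acetylacetone (pentane-2,4-dione); 2 methyl 3-bromo-4-methoxybenzoate
Product: 3 1-(3-bromo-4-methoxyphenyl)hexane-1,3,5-trione
Conditions: 1 (2 equiv), NaH (6 equiv), DME, reflux; then 1 M HCl, 0 °C
Reagents that add atoms: none
Why: Terminal aroylation of a 1,3-diketone dianion (crossed Claisen condensation), in which excess NaH takes the acetylacetone enolate on to the dianion, whose methyl carbanion attacks ester 2, while the aryl bromide is inert to NaH and the excess of 1 should suppress aroylation at both methyl groups.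

Step 2
Reactants: 3 1-(3-bromo-4-methoxyphenyl)hexane-1,3,5-trione
Product: 4 2-(3-bromo-4-methoxyphenyl)-6-methyl-4H-pyran-4-one
Conditions: conc. H2SO4, 0 °C; then ice water
Reagents that add atoms: none
Why: Acid-catalysed cyclodehydration of a 1,3,5-triketone, in which the enol oxygen of one terminal carbonyl adds to the other terminal carbonyl and water is lost, both directions of closure giving the same 4-pyranone, and the aroyl-deactivated bromoanisole ring should resist sulfonation at 0 °C.

Step 3
Reactants: 4 2-(3-bromo-4-methoxyphenyl)-6-methyl-4H-pyran-4-one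
Product: 5 2-[4-methoxy-3-(4,4,5,5-tetramethyl-1,3,2-dioxaborolan-2-yl)phenyl]-6-methyl-4H-pyran-4-one
Conditions: B2pin2, PdCl2(dppf) (3 mol %), KOAc, 1,4-dioxane, 90 °C
Reagents that add atoms: bis(pinacolato)diboron, CC1(C)OB(OC1(C)C)B1OC(C)(C)C(C)(C)O1
Why: Miyaura borylation, in which zerovalent palladium inserts into the C–Br bond, acetate-assisted transmetalation with B2pin2 and reductive elimination give the aryl pinacol boronate, and KOAc is too weak a base to affect the pyranone or its methyl group.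

Step 4
Reactants: 6 3,4,5-trimethoxyphenol
Product: 7 1-(6-hydroxy-2,3,4-trimethoxyphenyl)ethan-1-one
Conditions: AcOH, BF3·OEt2, 85 °C; then H2O
Reagents that add atoms: acetic acid, CC(=O)O
Why: BF3-promoted Friedel–Crafts acylation (Fries-type) of a phenol whose two ortho positions are equivalent and whose para position is blocked, so a single ortho-hydroxyacetophenone should form.

Step 5
Reactants: 7 1-(6-hydroxy-2,3,4-trimethoxyphenyl)ethan-1-one
Product: 8 1-(3-bromo-2-hydroxy-4,5,6-trimethoxyphenyl)ethan-1-one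
Conditions: NBS, MeCN, 0 °C to rt, dark
Reagents that add atoms: N-bromosuccinimide, O=C1CCC(=O)N1Br
Why: Electrophilic aromatic bromination at the only free ring position, which is ortho to the hydroxyl and ortho and para to methoxy groups and should therefore react far faster than the acetyl methyl group.

Step 6
Reactants: 8 1-(3-bromo-2-hydroxy-4,5,6-trimethoxyphenyl)ethan-1-one; 9 4-methoxybenzaldehyde
Product: 10 (E)-1-(3-bromo-2-hydroxy-4,5,6-trimethoxyphenyl)-3-(4-methoxyphenyl)prop-2-en-1-one
Conditions: KOH, EtOH, rt; then 1 M HCl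
Reagents that add atoms: none
Why: Claisen–Schmidt aldol condensation of the acetophenone enolate with a non-enolisable aldehyde, with loss of water giving the thermodynamically favoured E enone (the geometry is lost again in step 7).

Step 7
Reactants: 10 (E)-1-(3-bromo-2-hydroxy-4,5,6-trimethoxyphenyl)-3-(4-methoxyphenyl)prop-2-en-1-one
Product: 12 8-bromo-5,6,7-trimethoxy-2-(4-methoxyphenyl)-4H-chromen-4-one, via flavanone 11 (not isolated)
Conditions: I2 (10 mol %), DMSO, 130 °C
Reagents that add atoms: none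
Why: Iodine-catalysed oxidative cyclisation of a 2'-hydroxychalcone, in which oxa-Michael closure gives flavanone 11 and iodine dehydrogenates C2–C3 while DMSO turns the HI formed back into I2, with the aryl bromide and methyl ethers as spectators.

Step 8
Reactants: 5 2-[4-methoxy-3-(4,4,5,5-tetramethyl-1,3,2-dioxaborolan-2-yl)phenyl]-6-methyl-4H-pyran-4-one; 12 8-bromo-5,6,7-trimethoxy-2-(4-methoxyphenyl)-4H-chromen-4-one
Product: 13 5,6,7-trimethoxy-8-[2-methoxy-5-(6-methyl-4-oxo-4H-pyran-2-yl)phenyl]-2-(4-methoxyphenyl)-4H-chromen-4-one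
Conditions: Pd(OAc)2 (5 mol %), SPhos (10 mol %), K3PO4, toluene/H2O, 100 °C
Reagents that add atoms: none
Why: Suzuki–Miyaura coupling in which the electron-rich dialkylbiarylphosphine supports oxidative addition into the hindered C8–Br bond and reductive elimination to the tri-ortho-substituted biaryl, with boron on the less hindered partner and with only base-stable pyranone and chromone rings present.

Step 9
Reactants: 13 5,6,7-trimethoxy-8-[2-methoxy-5-(6-methyl-4-oxo-4H-pyran-2-yl)phenyl]-2-(4-methoxyphenyl)-4H-chromen-4-one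
Product: 14 {6-[4-methoxy-3-(5,6,7-trimethoxy-2-(4-methoxyphenyl)-4-oxo-4H-chromen-8-yl)phenyl]-4-oxo-4H-pyran-2-yl}acetic acid
Conditions: LiN(SiMe3)2 (2.2 equiv), THF, −78 °C; CO2; then cold 1 M HCl
Reagents that add atoms: carbon dioxide, O=C=O
Why: Lateral (vinylogous) metalation–carboxylation, in which the pyranone methyl protons are the only ones in 13 acidic enough for the hindered amide base, the delocalised anion takes up CO2 at the exocyclic carbon, and the excess base keeps the more acidic product from quenching unreacted anion.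

Step 10
Reactants: 14 {6-[4-methoxy-3-(5,6,7-trimethoxy-2-(4-methoxyphenyl)-4-oxo-4H-chromen-8-yl)phenyl]-4-oxo-4H-pyran-2-yl}acetic acid
Product: 17 methyl 4-{6-[4-methoxy-3-(5,6,7-trimethoxy-2-(4-methoxyphenyl)-4-oxo-4H-chromen-8-yl)phenyl]-4-oxo-4H-pyran-2-yl}-3-oxobutanoate, via acyl imidazolide 15 (not isolated), via acylmalonic half ester 16 (not isolated)
Conditions: CDI, THF, rt; then preformed Mg(O2CCH2CO2Me)2, THF, rt to 40 °C; then 1 M HCl, 0 °C
Reagents that add atoms: magnesium bis(methyl malonate) Mg(O2CCH2CO2Me)2, COC(=O)CC(=O)[O-].COC(=O)CC(=O)[O-].[Mg+2]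
Why: Masamune homologation, in which acyl imidazolide 15 acylates the magnesium enolate of methyl hydrogen malonate at carbon and acylmalonic half ester 16 loses CO2 on acidification, under near-neutral conditions where imidazole is too weak a base to start the ring closure of step 11.

Step 11
Reactants: 17 methyl 4-{6-[4-methoxy-3-(5,6,7-trimethoxy-2-(4-methoxyphenyl)-4-oxo-4H-chromen-8-yl)phenyl]-4-oxo-4H-pyran-2-yl}-3-oxobutanoate
Product: 19 8-[5-(5,7-dihydroxy-4-oxo-4H-chromen-2-yl)-2-methoxyphenyl]-5,6,7-trimethoxy-2-(4-methoxyphenyl)-4H-chromen-4-one, via triketone tautomer 18 (not isolated)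
Conditions: Mg(OMe)2 (6 equiv), MeOH, rt to 65 °C; then 1 M HCl
Reagents that add atoms: none
Why: Mg(OMe)2 chelates the keto ester and, by reversible proton transfer, gives the extended dienolate from the CH2 between pyranone and ketone, whose charge reaches C3 of the pyran-2-yl ring (the CH next to the chain-bearing carbon, C5 if the ring is numbered from the aryl-bearing carbon, future C4a); this carbon adds to the ester carbonyl (future C5), methoxide leaves to give triketone tautomer 18, and enolisation gives the aromatic 5,7-dihydroxy ring A of flavone 1. The closest known reaction type is the base-induced Claisen (Dieckmann-type) cyclisation of 3,5,7-triketo esters to acylphloroglucinols, here with the triketone locked as a 4-pyranone. The one new ring closes in a 6-(enolexo)-exo-trig acyl substitution. No stereocentre remains in the product, since the sp3 carbon of 18 is lost on enolisation. The step needs C-acylation at this one carbon ahead of aldol closure, retro-Claisen cleavage of the keto ester and opening of the pyranone or the chromone: the pyranone mask leaves no ketone placed for an aldol, magnesium chelation shields the keto ester and holds the chain folded over the attacking carbon, and the weakly nucleophilic magnesium base should spare the chromone of flavone 2 and the five methyl ethers. Aromatisation and formation of the magnesium chelate between the new C5 oxygen and the C4 carbonyl should make the closure irreversible.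

Step 12
Reactants: 19 8-[5-(5,7-dihydroxy-4-oxo-4H-chromen-2-yl)-2-methoxyphenyl]-5,6,7-trimethoxy-2-(4-methoxyphenyl)-4H-chromen-4-one
Product: 20 sumaflavone, 8-[5-(5,7-dihydroxy-4-oxo-4H-chromen-2-yl)-2-hydroxyphenyl]-5,6,7-trihydroxy-2-(4-hydroxyphenyl)-4H-chromen-4-one
Conditions: BBr3 (20 equiv), CH2Cl2, −78 °C to rt, then 40 °C; H2O, 0 °C, under argon
Reagents that add atoms: none
Why: Lewis acid cleavage of aryl methyl ethers, in which boron binds each ether oxygen and bromide removes the methyl group by SN2, and the aprotic medium at or below 40 °C should leave ring C of flavone 2 closed and so avoid a Wessely–Moser exchange of its C6 and C8 substituents.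

Compound list
1 | acetylacetone (pentane-2,4-dione) | CC(=O)CC(C)=O | starting material
2 | methyl 3-bromo-4-methoxybenzoate | COC(=O)c1ccc(OC)c(Br)c1 | starting material
3 | 1-(3-bromo-4-methoxyphenyl)hexane-1,3,5-trione | CC(=O)CC(=O)CC(=O)c1ccc(OC)c(Br)c1 | intermediate
4 | 2-(3-bromo-4-methoxyphenyl)-6-methyl-4H-pyran-4-one | Cc1cc(=O)cc(-c2ccc(OC)c(Br)c2)o1 | intermediate
5 | 2-[4-methoxy-3-(4,4,5,5-tetramethyl-1,3,2-dioxaborolan-2-yl)phenyl]-6-methyl-4H-pyran-4-one | Cc1cc(=O)cc(-c2ccc(OC)c(B3OC(C)(C)C(C)(C)O3)c2)o1 | intermediate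
6 | 3,4,5-trimethoxyphenol | COc1cc(O)cc(OC)c1OC | starting material
7 | 1-(6-hydroxy-2,3,4-trimethoxyphenyl)ethan-1-one | CC(=O)c1c(O)cc(OC)c(OC)c1OC | intermediate
8 | 1-(3-bromo-2-hydroxy-4,5,6-trimethoxyphenyl)ethan-1-one | CC(=O)c1c(O)c(Br)c(OC)c(OC)c1OC | intermediate
9 | 4-methoxybenzaldehyde | COc1ccc(C=O)cc1 | starting material
10 | (E)-1-(3-bromo-2-hydroxy-4,5,6-trimethoxyphenyl)-3-(4-methoxyphenyl)prop-2-en-1-one | COc1ccc(/C=C/C(=O)c2c(O)c(Br)c(OC)c(OC)c2OC)cc1 | intermediate
11 | 8-bromo-5,6,7-trimethoxy-2-(4-methoxyphenyl)-2,3-dihydro-4H-chromen-4-one (flavanone, racemic, not isolated) | COc1ccc(cc1)C1CC(=O)c2c(OC)c(OC)c(OC)c(Br)c2O1 | intermediate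
12 | 8-bromo-5,6,7-trimethoxy-2-(4-methoxyphenyl)-4H-chromen-4-one | COc1ccc(cc1)-c1cc(=O)c2c(OC)c(OC)c(OC)c(Br)c2o1 | intermediate
13 | 5,6,7-trimethoxy-8-[2-methoxy-5-(6-methyl-4-oxo-4H-pyran-2-yl)phenyl]-2-(4-methoxyphenyl)-4H-chromen-4-one | Cc1cc(=O)cc(-c2ccc(OC)c(c2)-c2c(OC)c(OC)c(OC)c3c(=O)cc(-c4ccc(OC)cc4)oc23)o1 | intermediate
14 | {6-[4-methoxy-3-(5,6,7-trimethoxy-2-(4-methoxyphenyl)-4-oxo-4H-chromen-8-yl)phenyl]-4-oxo-4H-pyran-2-yl}acetic acid | OC(=O)Cc1cc(=O)cc(-c2ccc(OC)c(c2)-c2c(OC)c(OC)c(OC)c3c(=O)cc(-c4ccc(OC)cc4)oc23)o1 | intermediate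
15 | acyl imidazolide of 14, 8-{5-[6-(2-(1H-imidazol-1-yl)-2-oxoethyl)-4-oxo-4H-pyran-2-yl]-2-methoxyphenyl}-5,6,7-trimethoxy-2-(4-methoxyphenyl)-4H-chromen-4-one (not isolated) | O=C(Cc1cc(=O)cc(-c2ccc(OC)c(c2)-c2c(OC)c(OC)c(OC)c3c(=O)cc(-c4ccc(OC)cc4)oc23)o1)n1ccnc1 | intermediate
16 | acylmalonic half ester, 2-(methoxycarbonyl)-3-oxo-4-{6-[4-methoxy-3-(5,6,7-trimethoxy-2-(4-methoxyphenyl)-4-oxo-4H-chromen-8-yl)phenyl]-4-oxo-4H-pyran-2-yl}butanoic acid (free-acid form of the magnesium chelate, configurationally labile, not isolated) | COC(=O)C(C(=O)O)C(=O)Cc1cc(=O)cc(-c2ccc(OC)c(c2)-c2c(OC)c(OC)c(OC)c3c(=O)cc(-c4ccc(OC)cc4)oc23)o1 | intermediate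
17 | methyl 4-{6-[4-methoxy-3-(5,6,7-trimethoxy-2-(4-methoxyphenyl)-4-oxo-4H-chromen-8-yl)phenyl]-4-oxo-4H-pyran-2-yl}-3-oxobutanoate | COC(=O)CC(=O)Cc1cc(=O)cc(-c2ccc(OC)c(c2)-c2c(OC)c(OC)c(OC)c3c(=O)cc(-c4ccc(OC)cc4)oc23)o1 | intermediate
18 | triketone tautomer of 19, 5,6,7-trimethoxy-8-[2-methoxy-5-(4,5,7-trioxo-4a,5,6,7-tetrahydro-4H-chromen-2-yl)phenyl]-2-(4-methoxyphenyl)-4H-chromen-4-one (racemic at C4a, not isolated) | O=C1CC(=O)C2C(=O)C=C(-c3ccc(OC)c(c3)-c3c(OC)c(OC)c(OC)c4c(=O)cc(-c5ccc(OC)cc5)oc34)OC2=C1 | intermediate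
19 | 8-[5-(5,7-dihydroxy-4-oxo-4H-chromen-2-yl)-2-methoxyphenyl]-5,6,7-trimethoxy-2-(4-methoxyphenyl)-4H-chromen-4-one | O=c1cc(-c2ccc(OC)c(c2)-c2c(OC)c(OC)c(OC)c3c(=O)cc(-c4ccc(OC)cc4)oc23)oc2cc(O)cc(O)c12 | intermediate
20 | sumaflavone, 8-[5-(5,7-dihydroxy-4-oxo-4H-chromen-2-yl)-2-hydroxyphenyl]-5,6,7-trihydroxy-2-(4-hydroxyphenyl)-4H-chromen-4-one | O=c1cc(-c2ccc(O)c(-c3c(O)c(O)c(O)c4c(=O)cc(-c5ccc(O)cc5)oc34)c2)oc2cc(O)cc(O)c12 | target

Total step count: 12. Longest linear sequence: 9 steps (steps 4 to 12, from 6); the other branch (steps 1 to 3) joins at step 8.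

Steps most likely to fail

Step 11 (key ring closure). The chain may rest as the unreactive magnesium chelate of the keto ester so that C-acylation stalls, while prolonged heating could let methoxide open the pyranone or cleave the keto ester by retro-Claisen fragmentation. The fallback gives up the late ring construction and joins two complete flavones. It sets out from 12 and returns to the route at 20. Commercial 1-(2-hydroxy-4,6-dimethoxyphenyl)ethan-1-one and 3-bromo-4-methoxybenzaldehyde are condensed (KOH, EtOH) to (E)-3-(3-bromo-4-methoxyphenyl)-1-(2-hydroxy-4,6-dimethoxyphenyl)prop-2-en-1-one F1. This is cyclised with I2 in DMSO to 2-(3-bromo-4-methoxyphenyl)-5,7-dimethoxy-4H-chromen-4-one F2 and borylated (B2pin2, PdCl2(dppf), KOAc) to 5,7-dimethoxy-2-[4-methoxy-3-(4,4,5,5-tetramethyl-1,3,2-dioxaborolan-2-yl)phenyl]-4H-chromen-4-one F3. Suzuki coupling of F3 with 12 under the conditions of step 8 should give sumaflavone heptamethyl ether F4, and BBr3 as in step 12 should cleave all seven ethers to 20.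

Step 9 (lateral carboxylation). Metalation of the poorly soluble substrate at −78 °C may be incomplete, the carboxylated product may transfer a proton to unreacted anion, and the pyranylacetic acid may lose CO2 during acidification and drying. The fallback installs the carboxyl carbon before the biaryl coupling, as a tert-butyl ester that tolerates base and is opened only by acid. It sets out from 4 and returns at 14. Compound 4 is metalated with LiN(SiMe3)2 (2.2 equiv, THF, −78 °C) and trapped with di-tert-butyl dicarbonate to give tert-butyl [6-(3-bromo-4-methoxyphenyl)-4-oxo-4H-pyran-2-yl]acetate F5. Miyaura borylation gives tert-butyl {6-[4-methoxy-3-(4,4,5,5-tetramethyl-1,3,2-dioxaborolan-2-yl)phenyl]-4-oxo-4H-pyran-2-yl}acetate F6, and Suzuki coupling with 12 as in step 8 gives tert-butyl {6-[4-methoxy-3-(5,6,7-trimethoxy-2-(4-methoxyphenyl)-4-oxo-4H-chromen-8-yl)phenyl]-4-oxo-4H-pyran-2-yl}acetate F7. Trifluoroacetic acid in CH2Cl2 at rt should then release acid 14 without base or heat.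

Step 8 (hindered biaryl coupling). Transmetalation onto the crowded arylpalladium bromide may be slow, so that protodeboronation of 5 and hydrodebromination of 12 outrun biaryl formation. The fallback replaces boron by tin and the Suzuki by a Stille coupling. It sets out from 4 and returns at 13. Compound 4 is stannylated (Me3SnSnMe3, Pd(PPh3)4, toluene, 110 °C) to 2-[4-methoxy-3-(trimethylstannyl)phenyl]-6-methyl-4H-pyran-4-one F8. Fluoride-activated Stille coupling of F8 with 12 (Pd[P(t-Bu)3]2, CsF, 1,4-dioxane, 100 °C), a combination known to serve crowded biaryls, should give 13 with no protodeboronation pathway.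

Further compounds
F1 | step 11 | (E)-3-(3-bromo-4-methoxyphenyl)-1-(2-hydroxy-4,6-dimethoxyphenyl)prop-2-en-1-one | COc1cc(O)c(C(=O)/C=C/c2ccc(OC)c(Br)c2)c(OC)c1
F2 | step 11 | 2-(3-bromo-4-methoxyphenyl)-5,7-dimethoxy-4H-chromen-4-one | COc1cc(OC)c2c(=O)cc(-c3ccc(OC)c(Br)c3)oc2c1
F3 | step 11 | 5,7-dimethoxy-2-[4-methoxy-3-(4,4,5,5-tetramethyl-1,3,2-dioxaborolan-2-yl)phenyl]-4H-chromen-4-one | COc1cc(OC)c2c(=O)cc(-c3ccc(OC)c(B4OC(C)(C)C(C)(C)O4)c3)oc2c1
F4 | step 11 | sumaflavone heptamethyl ether, 8-[5-(5,7-dimethoxy-4-oxo-4H-chromen-2-yl)-2-methoxyphenyl]-5,6,7-trimethoxy-2-(4-methoxyphenyl)-4H-chromen-4-one | COc1cc(OC)c2c(=O)cc(-c3ccc(OC)c(c3)-c3c(OC)c(OC)c(OC)c4c(=O)cc(-c5ccc(OC)cc5)oc34)oc2c1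
F5 | step 9 | tert-butyl [6-(3-bromo-4-methoxyphenyl)-4-oxo-4H-pyran-2-yl]acetate | CC(C)(C)OC(=O)Cc1cc(=O)cc(-c2ccc(OC)c(Br)c2)o1
F6 | step 9 | tert-butyl {6-[4-methoxy-3-(4,4,5,5-tetramethyl-1,3,2-dioxaborolan-2-yl)phenyl]-4-oxo-4H-pyran-2-yl}acetate | CC(C)(C)OC(=O)Cc1cc(=O)cc(-c2ccc(OC)c(B3OC(C)(C)C(C)(C)O3)c2)o1
F7 | step 9 | tert-butyl {6-[4-methoxy-3-(5,6,7-trimethoxy-2-(4-methoxyphenyl)-4-oxo-4H-chromen-8-yl)phenyl]-4-oxo-4H-pyran-2-yl}acetate | CC(C)(C)OC(=O)Cc1cc(=O)cc(-c2ccc(OC)c(c2)-c2c(OC)c(OC)c(OC)c3c(=O)cc(-c4ccc(OC)cc4)oc23)o1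
F8 | step 8 | 2-[4-methoxy-3-(trimethylstannyl)phenyl]-6-methyl-4H-pyran-4-one | Cc1cc(=O)cc(-c2ccc(OC)c([Sn](C)(C)C)c2)o1
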